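## Retrosynthetic overview

1. The C7 hydroperoxide and C8=C19 methylene come last, from a singlet-oxygen ene reaction on the 7E-alkene of the 13-acetate; the acetate and the exocyclic methylene are added just before.
2. The 14-membered ring (second ring formed) is closed at C13–C14 by a SmI2 ketyl–ketyl (pinacol) macrocyclisation of an acyclic enal/aldehyde, which creates both carbinol centres; the γ-lactone (third ring) closes in the same flask from the C14 alkoxide and a pendant methyl ester.
3. The acyclic dialdehyde comes from cross-metathesis with methacrolein (C11=C12), a photoredox enamine α-alkylation (C1–C15, sets C1) and SN2 alkylation of an epoxy triflate by a metalloenamine (C1–C2).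
4. The epoxide (first ring, C3/C4) comes from Sharpless epoxidation of a trienol.
5. The trienol comes from a B-alkyl Suzuki union (C6–C7) of a dienol-derived borane with a vinyl iodide made by carboalumination.

Assumption: locants follow cembrane numbering (C1 carries C15–C17, epoxide at C3/C4, OOH at C7, OAc at C13, lactone oxygen on C14), and compounds 1, 4, 9, 13 and 15 are taken as purchasable.

## Route

Step 1
Reactants: 1 hex-1-en-5-yne
Product: 3 (1E)-1-iodo-2-methylhexa-1,5-diene, via alkenylalane 2 (not isolated)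
Conditions: Me3Al (2 equiv), Cp2ZrCl2 (0.25 equiv), CH2Cl2, 0 °C → rt; then I2, THF, −30 → 0 °C
Reagents that add atoms: trimethylaluminium, C[Al](C)C; iodine, II
Why: Negishi zirconium-catalysed carboalumination adds Me–Al syn and regioselectively across the terminal alkyne (the terminal alkene is inert here), and iodinolysis of the C–Al bond with retention fixes the E trisubstituted alkene (future C7=C8).

Step 2
Reactants: 4 (2E)-3-methylpent-2-en-4-yn-1-ol
Product: 5 (2E)-3-methylpenta-2,4-dien-1-ol
Conditions: H2 (1 atm), Pd/CaCO3 poisoned with Pb(OAc)2, quinoline, EtOAc, rt, stopped after 1 equiv H2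
Reagents that add atoms: none
Why: Lindlar semi-hydrogenation reduces the terminal alkyne to the vinyl group and leaves the E trisubstituted alkene untouched; no stereocentre is formed.

Step 3
Reactants: 5 (2E)-3-methylpenta-2,4-dien-1-ol; 3 (1E)-1-iodo-2-methylhexa-1,5-diene
Product: 7 (2E,6E)-3,7-dimethylundeca-2,6,10-trien-1-ol, via bis(9-BBN) adduct 6 (not isolated)
Conditions: 9-BBN (2.2 equiv), THF, 0 °C → rt; then 3, PdCl2(dppf) (5 mol%), AsPh3, Cs2CO3, DMF/H2O, rt
Reagents that add atoms: none
Why: 9-BBN hydroborates only the terminal carbon of the diene (one further equivalent is taken up by the hydroxyl), and the B-alkyl Suzuki–Miyaura coupling joins C6 to C7 with retention of both alkene geometries.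

Step 4
Reactants: 7 (2E,6E)-3,7-dimethylundeca-2,6,10-trien-1-ol
Product: 8 [(2S,3S)-3-methyl-3-[(3E)-4-methylocta-3,7-dien-1-yl]oxiran-2-yl]methanol
Conditions: Ti(OiPr)4 (10 mol%), L-(+)-DET (12 mol%), t-BuOOH, 4 Å MS, CH2Cl2, −20 °C
Reagents that add atoms: tert-butyl hydroperoxide, CC(C)(C)OO
Why: Sharpless asymmetric epoxidation touches only the allylic-alcohol alkene, and L-(+)-tartrate delivers oxygen to the face that gives the (2S,3S)-epoxide (as with geraniol), setting C3 and C4 of the target.

Step 5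
Reactants: 8 [(2S,3S)-3-methyl-3-[(3E)-4-methylocta-3,7-dien-1-yl]oxiran-2-yl]methanol; 9 (E)-N-tert-butylethanimine
Product: 12 3-[(2S,3S)-3-methyl-3-[(3E)-4-methylocta-3,7-dien-1-yl]oxiran-2-yl]propanal, via epoxy triflate 10 (not isolated), via N-tert-butyl aldimine 11 (not isolated)
Conditions: n-BuLi, THF, −78 °C; Tf2O; then LiCH2CH=N-t-Bu (from 9 and LDA, THF, 0 °C), −78 °C; then NaOAc/AcOH buffer (pH 4.5), 0 °C
Reagents that add atoms: water, O
Why: Stork–Wittig metalloenamine alkylation, in which the aza-enolate displaces the primary triflate by SN2 far faster than it opens the trisubstituted epoxide, and the aldimine is hydrolysed at a pH the epoxide tolerates; the epoxide centres are untouched.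

Step 6
Reactants: 12 3-[(2S,3S)-3-methyl-3-[(3E)-4-methylocta-3,7-dien-1-yl]oxiran-2-yl]propanal; 13 methyl bromoacetate
Product: 14 methyl (3R)-3-formyl-4-[(2S,3S)-3-methyl-3-[(3E)-4-methylocta-3,7-dien-1-yl]oxiran-2-yl]butanoate
Conditions: fac-Ir(ppy)3 (1 mol%), trans-2-tert-butyl-3,5-dimethylimidazolidin-4-one·TfOH (20 mol%, enantiomer giving the 3R aldehyde), 2,6-lutidine, DMF, blue LEDs, rt
Reagents that add atoms: none
Why: Proposed new method: excited fac-Ir(ppy)3 reduces the bromoacetate to the electrophilic •CH2CO2Me radical, which adds to the chiral enamine on the face away from the tert-butyl group (setting C1), and the α-amino radical is then oxidised to the iminium and hydrolysed; the closest known reaction is the photoredox organocatalytic α-alkylation of aldehydes with bromomalonates, phenacyl bromides and bromoacetonitrile.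

Step 7
Reactants: 14 methyl (3R)-3-formyl-4-[(2S,3S)-3-methyl-3-[(3E)-4-methylocta-3,7-dien-1-yl]oxiran-2-yl]butanoate; 15 methacrolein
Product: 16 methyl (3R)-3-formyl-4-[(2S,3S)-3-methyl-3-[(3E,7E)-4,8-dimethyl-9-oxonona-3,7-dien-1-yl]oxiran-2-yl]butanoate
Conditions: 15 (5 equiv), second-generation Grubbs catalyst RuCl2(=CHPh)(PCy3)(SIMes) (5 mol%), CH2Cl2, 40 °C
Reagents that add atoms: none
Why: Olefin cross-metathesis of the terminal alkene with methacrolein gives the E 2-methyl enal (C11=C12) under thermodynamic control, while the trisubstituted alkene does not engage.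

Step 8
Reactants: 16 methyl (3R)-3-formyl-4-[(2S,3S)-3-methyl-3-[(3E,7E)-4,8-dimethyl-9-oxonona-3,7-dien-1-yl]oxiran-2-yl]butanoate
Product: 18 (1R,3S,4S,7E,11E,13S,14R)-3,4-epoxy-13-hydroxy-17-norcembra-7,11-dien-16,14-olide, via bis(diiodosamarium) diolate 17 (not isolated)
Conditions: SmI2 (2.5 equiv), THF, 0 °C → rt, syringe-pump addition of 16 (final 2 mM); then aq Na2S2O3/NaHCO3
Reagents that add atoms: none
Why: Intramolecular pinacol coupling, in which the two samarium ketyl radicals join at C13–C14 under high dilution to close the 14-membered ring; the samarium-bridged diolate should give the cis (erythro) diol, Felkin–Anh approach anti to the ring chain on C1 should give 14R (hence 13S), and the C14 alkoxide then closes the five-membered lactone onto the methyl ester faster than the C13 alkoxide can form a six-membered one.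

Step 9
Reactants: 18 (1R,3S,4S,7E,11E,13S,14R)-3,4-epoxy-13-hydroxy-17-norcembra-7,11-dien-16,14-olide
Product: 21 (1R,3S,4S,7E,11E,13S,14R)-3,4-epoxy-13-hydroxycembra-7,11,15(17)-trien-16,14-olide, via Mannich base 19 (not isolated), via trimethylammonium iodide 20 (not isolated)
Conditions: LDA (2.5 equiv), THF, −78 °C; CH2=NMe2+ I−, −78 → 0 °C; then MeI, CH2Cl2/MeOH, rt; then aq NaHCO3
Reagents that add atoms: N,N-dimethylmethyleneiminium iodide, C=[N+](C)C.[I-]
Why: Eschenmoser α-methylenation, in which the alkoxide/enolate dianion undergoes a Mannich reaction at C15 and quaternisation followed by Hofmann-type elimination gives the exocyclic alkene; C1 and C14 are not enolisable under these conditions and stay fixed.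

Step 10
Reactants: 21 (1R,3S,4S,7E,11E,13S,14R)-3,4-epoxy-13-hydroxycembra-7,11,15(17)-trien-16,14-olide
Product: 22 (1R,3S,4S,7E,11E,13S,14R)-13-acetoxy-3,4-epoxycembra-7,11,15(17)-trien-16,14-olide
Conditions: Ac2O, pyridine, DMAP (cat.), CH2Cl2, 0 °C → rt
Reagents that add atoms: acetic anhydride, CC(=O)OC(C)=O
Why: DMAP-catalysed acylation of the only free hydroxyl, with retention at C13.

Step 11
Reactants: 22 (1R,3S,4S,7E,11E,13S,14R)-13-acetoxy-3,4-epoxycembra-7,11,15(17)-trien-16,14-olide
Product: 23 (1R,3S,4S,7R,11E,13S,14R)-13-acetoxy-3,4-epoxy-7-hydroperoxycembra-8(19),11,15(17)-trien-16,14-olide (CNP0166375.2)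
Conditions: O2, tetraphenylporphyrin (cat.), visible light, CH2Cl2, −20 °C, to about 60% conversion
Reagents that add atoms: oxygen, O=O
Why: Schenck ene reaction, in which singlet oxygen attacks the only electron-rich alkene (C11=C12 is deactivated by the allylic acetate, C15=C17 is electron-poor), abstracts a C19 methyl hydrogen and bonds to C7 from the outer face of the macrocycle to give the 7R hydroperoxide, which is separated from the 8-hydroperoxy-6-ene isomer.

## Compound list

1 | hex-1-en-5-yne | C=CCCC#C | starting material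
2 | dimethyl[(1E)-2-methylhexa-1,5-dien-1-yl]alumane | C[Al](C)/C=C(\C)CCC=C | intermediate
3 | (1E)-1-iodo-2-methylhexa-1,5-diene | I/C=C(\C)CCC=C | intermediate
4 | (2E)-3-methylpent-2-en-4-yn-1-ol | OC/C=C(\C)C#C | starting material
5 | (2E)-3-methylpenta-2,4-dien-1-ol | OC/C=C(\C)C=C | intermediate
6 | 9-{[(2E)-5-(9-borabicyclo[3.3.1]nonan-9-yl)-3-methylpent-2-en-1-yl]oxy}-9-borabicyclo[3.3.1]nonane | B1(OC/C=C(\C)CCB2C3CCCC2CCC3)C2CCCC1CCC2 | intermediate
7 | (2E,6E)-3,7-dimethylundeca-2,6,10-trien-1-ol | OC/C=C(\C)CC/C=C(\C)CCC=C | intermediate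
8 | [(2S,3S)-3-methyl-3-[(3E)-4-methylocta-3,7-dien-1-yl]oxiran-2-yl]methanol | OC[C@@H]1O[C@@]1(C)CC/C=C(\C)CCC=C | intermediate
9 | (E)-N-tert-butylethanimine | C/C=N/C(C)(C)C | starting material
10 | [(2S,3S)-3-methyl-3-[(3E)-4-methylocta-3,7-dien-1-yl]oxiran-2-yl]methyl trifluoromethanesulfonate | O=S(=O)(OC[C@@H]1O[C@@]1(C)CC/C=C(\C)CCC=C)C(F)(F)F | intermediate
11 | (1E)-N-tert-butyl-3-[(2S,3S)-3-methyl-3-[(3E)-4-methylocta-3,7-dien-1-yl]oxiran-2-yl]propan-1-imine | CC(C)(C)/N=C/CC[C@@H]1O[C@@]1(C)CC/C=C(\C)CCC=C | intermediate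
12 | 3-[(2S,3S)-3-methyl-3-[(3E)-4-methylocta-3,7-dien-1-yl]oxiran-2-yl]propanal | O=CCC[C@@H]1O[C@@]1(C)CC/C=C(\C)CCC=C | intermediate
13 | methyl bromoacetate | COC(=O)CBr | starting material
14 | methyl (3R)-3-formyl-4-[(2S,3S)-3-methyl-3-[(3E)-4-methylocta-3,7-dien-1-yl]oxiran-2-yl]butanoate | O=C[C@@H](CC(=O)OC)C[C@@H]1O[C@@]1(C)CC/C=C(\C)CCC=C | intermediate
15 | methacrolein (2-methylprop-2-enal) | CC(=C)C=O | starting material
16 | methyl (3R)-3-formyl-4-[(2S,3S)-3-methyl-3-[(3E,7E)-4,8-dimethyl-9-oxonona-3,7-dien-1-yl]oxiran-2-yl]butanoate | O=C[C@@H](CC(=O)OC)C[C@@H]1O[C@@]1(C)CC/C=C(\C)CC/C=C(\C)C=O | intermediate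
17 | bis(diiodosamarium) 13,14-diolate of the macrocyclic methyl ester (cembrane numbering: 1R,3S,4S,13S,14R; 3,4-epoxide; 7E,11E; CH2CO2Me on C1) | I[Sm](I)O[C@@H]1[C@@H](CC(=O)OC)C[C@@H]2O[C@@]2(C)CC/C=C(\C)CC/C=C(\C)[C@@H]1O[Sm](I)I | intermediate
18 | (1R,3S,4S,7E,11E,13S,14R)-3,4-epoxy-13-hydroxy-17-norcembra-7,11-dien-16,14-olide (trans-fused γ-lactone, CH2 at C15) | C1C(=O)O[C@@H]2[C@@H]1C[C@@H]1O[C@@]1(C)CC/C=C(\C)CC/C=C(\C)[C@@H]2O | intermediate
19 | 15-[(dimethylamino)methyl] derivative of 18 (Mannich base, C15 epimers) | CN(C)CC1C(=O)O[C@@H]2[C@@H]1C[C@@H]1O[C@@]1(C)CC/C=C(\C)CC/C=C(\C)[C@@H]2O | intermediate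
20 | 15-[(trimethylammonio)methyl] derivative of 18, iodide (C15 epimers) | C[N+](C)(C)CC1C(=O)O[C@@H]2[C@@H]1C[C@@H]1O[C@@]1(C)CC/C=C(\C)CC/C=C(\C)[C@@H]2O.[I-] | intermediate
21 | (1R,3S,4S,7E,11E,13S,14R)-3,4-epoxy-13-hydroxycembra-7,11,15(17)-trien-16,14-olide | C=C1C(=O)O[C@@H]2[C@@H]1C[C@@H]1O[C@@]1(C)CC/C=C(\C)CC/C=C(\C)[C@@H]2O | intermediate
22 | (1R,3S,4S,7E,11E,13S,14R)-13-acetoxy-3,4-epoxycembra-7,11,15(17)-trien-16,14-olide | C=C1C(=O)O[C@@H]2[C@@H]1C[C@@H]1O[C@@]1(C)CC/C=C(\C)CC/C=C(\C)[C@@H]2OC(C)=O | intermediate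
23 | (1R,3S,4S,7R,11E,13S,14R)-13-acetoxy-3,4-epoxy-7-hydroperoxycembra-8(19),11,15(17)-trien-16,14-olide (CNP0166375.2) | C=C1C(=O)O[C@@H]2[C@@H]1C[C@@H]1O[C@@]1(C)CC[C@@H](OO)C(=C)CC/C=C(\C)[C@@H]2OC(C)=O | target

## Step count and risks

Total step count: 11. Longest linear sequence: 10 steps (steps 2–11 from 4; equally steps 1 and 3–11 from 1).

The three steps most likely to fail:

The macrocyclisation in step 8 is the largest risk: oligomerisation, simple reduction of the enal, or formation of the trans diol or the C14 epimer could each dominate. The fallback sets out from 16 and replaces ketyl–ketyl coupling by a polar, closed-transition-state organochromium addition (Takai cross-pinacol-type coupling). CrCl2 and Me3SiCl in THF under high dilution convert only the enal into a γ-siloxyallylchromium species. This adds through its oxygen-bearing carbon to the C14 aldehyde, the chromium alkoxide lactonises onto the methyl ester, and the product is the 13-O-trimethylsilyl ether of the hydroxy lactone F3. Citric acid in MeOH removes the silyl group, and the route is rejoined at 18.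

The photoredox alkylation in step 6 may fail because methyl bromoacetate is harder to reduce than the usual radical precursors, or because the 4,5-epoxy aldehyde does not survive the amine salt. The fallback sets out from 12 and uses a stoichiometric auxiliary and polar enolate chemistry instead. Condensation with RAMP gives the RAMP hydrazone of 12 F1. Deprotonation with LDA at −78 °C and alkylation with methyl bromoacetate at −100 °C gives the alkylated RAMP hydrazone F2, with the 3R centre expected from the Enders model. Buffered aqueous CuCl2 in THF cleaves the hydrazone without racemisation, and the route is rejoined at 14.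

The ene reaction in step 11 may give mainly the 8-hydroperoxy-6-ene isomer or the C7 epimer. The fallback sets out from 22 and separates the regiochemical event from the C–O bond formation. Ene-type chlorination with HOCl (Ca(OCl)2, CO2, CH2Cl2/H2O, 0 °C) takes a hydrogen from the C19 methyl with high preference and gives the 7-chloro-8(19)-ene F4 as C7 epimers. AgOTf-assisted substitution with anhydrous H2O2 in Et2O at 0 °C (2,6-di-tert-butylpyridine as acid scavenger) then gives 23, which is separated by HPLC from its C7 epimer and the primary C19 hydroperoxide.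

Further compounds

F1 | step 6 | RAMP hydrazone of 12: (1E)-N-[(2R)-2-(methoxymethyl)pyrrolidin-1-yl]-3-[(2S,3S)-3-methyl-3-[(3E)-4-methylocta-3,7-dien-1-yl]oxiran-2-yl]propan-1-imine | COC[C@H]1CCCN1/N=C/CC[C@@H]1O[C@@]1(C)CC/C=C(\C)CCC=C
F2 | step 6 | alkylated RAMP hydrazone: methyl (3R)-3-[(E)-{[(2R)-2-(methoxymethyl)pyrrolidin-1-yl]imino}methyl]-4-[(2S,3S)-3-methyl-3-[(3E)-4-methylocta-3,7-dien-1-yl]oxiran-2-yl]butanoate | COC[C@H]1CCCN1/N=C/[C@@H](CC(=O)OC)C[C@@H]1O[C@@]1(C)CC/C=C(\C)CCC=C
F3 | step 8 | 13-O-trimethylsilyl ether of 18 | C1C(=O)O[C@@H]2[C@@H]1C[C@@H]1O[C@@]1(C)CC/C=C(\C)CC/C=C(\C)[C@@H]2O[Si](C)(C)C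
F4 | step 11 | (1R,3S,4S,11E,13S,14R)-13-acetoxy-7-chloro-3,4-epoxycembra-8(19),11,15(17)-trien-16,14-olide (C7 epimers) | C=C1C(=O)O[C@@H]2[C@@H]1C[C@@H]1O[C@@]1(C)CCC(Cl)C(=C)CC/C=C(\C)[C@@H]2OC(C)=O
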